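**Retrosynthetic overview**
1. Target 18 ⇐ triene diacetate 17 by a Schenck ene reaction of singlet oxygen at C1=C10 (C1–O bond, C1 stereocentre and exocyclic alkene in the last step).
2. 17 ⇐ butenolide 15 ⇐ spiro-epoxy lactone 13: the C13 acetate and the C7=C11 alkene come from an acylative, eliminative epoxide opening (new).
3. 13 ⇐ keto glycidate 11: catalyst-controlled reduction at C6, then the γ-lactone closes through the C6–O–C12 bond.
4. 11 ⇐ carbinol 6 + ethyl bromopyruvate 7: anionic oxy-Cope ring expansion gives the ten-membered ring; its enolate is trapped as the glycidate (C7–C11 and C13–O bonds).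
5. 6 ⇐ (S)-carvone 1 + vinylmagnesium bromide 5 (C3 from the chiral pool, C6 oxygen by allylic C–H oxidation). Ring order: cyclohexene (from 1) → ten-membered carbocycle → oxirane → γ-lactone.

Assumption: germacrane numbering is used for the ten-membered compounds (C1 = CH–OOH, C3 = CH–OAc, C4=C5, C6 = lactone CH–O, C7=C11, C12 = lactone C=O, C13 = CH2OAc, C14 on C10, C15 on C4); C7 and C11 of compounds 10 to 14 are carried as epimer mixtures (left undefined in the SMILES) because step 7 makes both sp2.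

**Route**

Step 1
Reactants: 1 (S)-(+)-carvone
Product: 2 (1S,5S)-2-methyl-5-(prop-1-en-2-yl)cyclohex-2-en-1-ol (cis-carveol)
Conditions: NaBH4, CeCl3·7H2O, MeOH, 0 °C
Reagents that add atoms: none
Why: Luche 1,2-reduction of the enone, which is known to give the cis allylic alcohol from carvone with high selectivity, so the future C3 carbinol is set as 1S.

Step 2
Reactants: 2 (1S,5S)-cis-carveol
Product: 3 tert-butyldimethyl{[(1S,5S)-2-methyl-5-(prop-1-en-2-yl)cyclohex-2-en-1-yl]oxy}silane
Conditions: TBSCl, imidazole, DMF, rt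
Reagents that add atoms: tert-butyldimethylsilyl chloride, CC(C)(C)[Si](C)(C)Cl
Why: Standard silylation at oxygen (no stereocentre touched); the silyl ether survives the Grignard and potassium hydride steps and keeps the later Z-γ-oxy enone from closing to a hemiketal or furan.

Step 3
Reactants: 3 cis-carveol TBS ether
Product: 4 (4S,6S)-4-[(tert-butyldimethylsilyl)oxy]-3-methyl-6-(prop-1-en-2-yl)cyclohex-2-en-1-one
Conditions: Rh2(cap)4 (cap = caprolactamate, 1 mol%), t-BuOOH (70% in water), K2CO3, CH2Cl2, rt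
Reagents that add atoms: tert-butyl hydroperoxide, CC(C)(C)OO
Why: Radical-chain allylic C–H oxidation by tert-butylperoxyl radicals at the only ring allylic CH2, forming the C–O bond that becomes the lactone oxygen; the C–H next to the silyloxy group is shielded, and isopropenyl groups are tolerated as in valencene-to-nootkatone oxidations.

Step 4
Reactants: 4 silyloxy enone; 5 vinylmagnesium bromide
Product: 6 (1S,4S,6S)-4-[(tert-butyldimethylsilyl)oxy]-1-ethenyl-3-methyl-6-(prop-1-en-2-yl)cyclohex-2-en-1-ol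
Conditions: THF, −78 °C; NH4Cl (aq)
Reagents that add atoms: none
Why: Grignard 1,2-addition to the β,β-disubstituted enone from the face opposite the adjacent isopropenyl group (equatorial attack) sets C1 as 1S with the two alkenyl groups trans-diequatorial, the arrangement needed for a chair oxy-Cope.

Step 5
Reactants: 6 divinyl carbinol; 7 ethyl bromopyruvate
Product: 11 ethyl 2-[(3Z,5S,7E)-5-[(tert-butyldimethylsilyl)oxy]-4,8-dimethyl-2-oxocyclodeca-3,7-dien-1-yl]oxirane-2-carboxylate, via potassium alkoxide 8 (not isolated), via potassium enolate 9 (not isolated), via potassium bromo-aldolate 10 (not isolated)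
Conditions: KH, 18-crown-6, THF, 0 °C to rt; then 7, −78 to −20 °C; NH4Cl (aq)
Reagents that add atoms: none
Why: Anionic oxy-Cope rearrangement through a chair transition state gives the ten-membered ring with the 1(10)E alkene and keeps the cyclohexene alkene as 4Z, and the regiodefined enolate is trapped in a Darzens-type aldol addition and oxirane closure onto the ketone carbon of 7; C7 and C11 form as an epimer mixture that step 7 erases.

Step 6
Reactants: 11 keto glycidate
Product: 13 (3S,6R)-3-[(tert-butyldimethylsilyl)oxy]-11,13-epoxygermacra-1(10)E,4Z-dien-12,6-olide, via hydroxy ester 12 (not isolated)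
Conditions: 2-methyl-CBS-oxazaborolidine (0.2 equiv, enantiomer chosen for the 6R alcohol), catecholborane, toluene, −78 °C; MeOH; then PPTS (cat.), CH2Cl2, rt
Reagents that add atoms: none
Why: Corey–Bakshi–Shibata 1,2-reduction in which the catalyst, not the C7/C11 epimer mixture, sets C6: with the branched C7 substituent as the large group and the Z-alkenyl as the small one the chosen catalyst enantiomer gives 6R, and the new hydroxyl then closes on the ethyl ester (5-exo-trig lactonisation).

Step 7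
Reactants: 13 spiro-epoxy lactone
Product: 15 (3S,6R)-13-acetoxy-3-[(tert-butyldimethylsilyl)oxy]germacra-1(10)E,4Z,7(11)-trien-12,6-olide, via dioxolanylium triflate 14 (not isolated)
Conditions: Ac2O, Me3SiOTf, 2,6-di-tert-butyl-4-methylpyridine, CH2Cl2, −78 to −20 °C
Reagents that add atoms: acetic anhydride, CC(=O)OC(C)=O
Why: Proposed new method: acylative eliminative opening of a glycidic spiro-epoxide, in which acetyl triflate made in situ acylates the oxirane oxygen, the acyl oxygen closes onto C13 to give the spiro 2-methyl-1,3-dioxolan-2-ylium ion 14, and the hindered pyridine removes H7 in an E2 step that can only break the C11–O bond (the C13 hydrogens cannot become anti-periplanar inside the five-membered ring), so the acetate ends on C13 and the C7=C11 alkene forms with its geometry fixed by the lactone ring while both C7 and C11 stereocentres vanish; the closest known reaction types are the opening of epoxides by acylium ions to dioxolan-2-ylium salts and the silyl triflate/amine isomerisation of epoxides to allylic silyl ethers.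

Step 8
Reactants: 15 silyl-protected acetoxy butenolide
Product: 17 (3S,6R)-3,13-diacetoxygermacra-1(10)E,4Z,7(11)-trien-12,6-olide, via C3 alcohol 16 (not isolated)
Conditions: HF·pyridine, THF/pyridine, 0 °C to rt; then Ac2O, DMAP, 0 °C to rt
Reagents that add atoms: acetic anhydride, CC(=O)OC(C)=O
Why: Fluoride desilylation followed in the same flask by DMAP-catalysed acetylation; both occur at oxygen so C3 stays S, and the weakly basic medium leaves the doubly allylic C6–H untouched.

Step 9
Reactants: 17 triene diacetate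
Product: 18 (1R,3S,6R)-3,13-diacetoxy-1-hydroperoxygermacra-4Z,7(11),10(14)-trien-12,6-olide (CNP0174966.1)
Conditions: O2, hν (white LED), 5,10,15,20-tetraphenylporphyrin (1 mol%), CH2Cl2, −20 °C
Reagents that add atoms: dioxygen, O=O
Why: Schenck ene reaction in which singlet oxygen attacks only the electron-rich C1=C10 alkene (C4=C5 is deactivated by two allylic C–O bonds, C7=C11 is conjugated) at C1 from the outer face of the macrocycle and takes a C14 methyl hydrogen, giving the 1R (1β) hydroperoxide and the exocyclic alkene as in the photo-oxygenation of costunolide and parthenolide to their 1β-hydroperoxides.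

**Compound list**
1 | (S)-(+)-carvone, (5S)-2-methyl-5-(prop-1-en-2-yl)cyclohex-2-en-1-one | CC(=C)[C@H]1CC=C(C)C(=O)C1 | starting material
2 | (1S,5S)-2-methyl-5-(prop-1-en-2-yl)cyclohex-2-en-1-ol (cis-carveol) | CC(=C)[C@H]1CC=C(C)[C@@H](O)C1 | intermediate
3 | tert-butyldimethyl{[(1S,5S)-2-methyl-5-(prop-1-en-2-yl)cyclohex-2-en-1-yl]oxy}silane | CC(=C)[C@H]1CC=C(C)[C@@H](O[Si](C)(C)C(C)(C)C)C1 | intermediate
4 | (4S,6S)-4-[(tert-butyldimethylsilyl)oxy]-3-methyl-6-(prop-1-en-2-yl)cyclohex-2-en-1-one | CC(=C)[C@H]1C(=O)C=C(C)[C@@H](O[Si](C)(C)C(C)(C)C)C1 | intermediate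
5 | vinylmagnesium bromide | C=C[Mg]Br | starting material
6 | (1S,4S,6S)-4-[(tert-butyldimethylsilyl)oxy]-1-ethenyl-3-methyl-6-(prop-1-en-2-yl)cyclohex-2-en-1-ol | CC(=C)[C@H]1[C@](O)(C=C)C=C(C)[C@@H](O[Si](C)(C)C(C)(C)C)C1 | intermediate
7 | ethyl bromopyruvate (ethyl 3-bromo-2-oxopropanoate) | CCOC(=O)C(=O)CBr | starting material
8 | potassium alkoxide of 6 | CC(=C)[C@H]1[C@]([O-])(C=C)C=C(C)[C@@H](O[Si](C)(C)C(C)(C)C)C1.[K+] | intermediate
9 | potassium (2Z,4S,6E)-4-[(tert-butyldimethylsilyl)oxy]-3,7-dimethylcyclodeca-1(10),2,6-trien-1-olate (C6 enolate, germacrane numbering) | [K+].[O-]C1=CCC/C(C)=C/C[C@H](O[Si](C)(C)C(C)(C)C)/C(C)=C\1 | intermediate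
10 | potassium alkoxide of ethyl 3-bromo-2-hydroxy-2-[(3Z,5S,7E)-5-[(tert-butyldimethylsilyl)oxy]-4,8-dimethyl-2-oxocyclodeca-3,7-dien-1-yl]propanoate | CCOC(=O)C([O-])(CBr)C1CC/C(C)=C/C[C@H](O[Si](C)(C)C(C)(C)C)/C(C)=C\C1=O.[K+] | intermediate
11 | ethyl 2-[(3Z,5S,7E)-5-[(tert-butyldimethylsilyl)oxy]-4,8-dimethyl-2-oxocyclodeca-3,7-dien-1-yl]oxirane-2-carboxylate | CCOC(=O)C1(CO1)C2CC/C(C)=C/C[C@H](O[Si](C)(C)C(C)(C)C)/C(C)=C\C2=O | intermediate
12 | ethyl 2-[(2R,3Z,5S,7E)-5-[(tert-butyldimethylsilyl)oxy]-2-hydroxy-4,8-dimethylcyclodeca-3,7-dien-1-yl]oxirane-2-carboxylate | CCOC(=O)C1(CO1)C2CC/C(C)=C/C[C@H](O[Si](C)(C)C(C)(C)C)/C(C)=C\[C@H]2O | intermediate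
13 | (3S,6R)-3-[(tert-butyldimethylsilyl)oxy]-11,13-epoxygermacra-1(10)E,4Z-dien-12,6-olide | C/C1=C\C[C@H](O[Si](C)(C)C(C)(C)C)/C(C)=C\[C@H]2OC(=O)C3(CO3)C2CC1 | intermediate
14 | spiro 2-methyl-1,3-dioxolan-2-ylium triflate bridging C11 and C13 of 13 | C/C1=C\C[C@H](O[Si](C)(C)C(C)(C)C)/C(C)=C\[C@H]2OC(=O)C3(CO[C+](C)O3)C2CC1.[O-]S(=O)(=O)C(F)(F)F | intermediate
15 | (3S,6R)-13-acetoxy-3-[(tert-butyldimethylsilyl)oxy]germacra-1(10)E,4Z,7(11)-trien-12,6-olide | C/C1=C\C[C@H](O[Si](C)(C)C(C)(C)C)/C(C)=C\[C@H]2OC(=O)C(COC(C)=O)=C2CC1 | intermediate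
16 | (3S,6R)-13-acetoxy-3-hydroxygermacra-1(10)E,4Z,7(11)-trien-12,6-olide | C/C1=C\C[C@H](O)/C(C)=C\[C@H]2OC(=O)C(COC(C)=O)=C2CC1 | intermediate
17 | (3S,6R)-3,13-diacetoxygermacra-1(10)E,4Z,7(11)-trien-12,6-olide | C/C1=C\C[C@H](OC(C)=O)/C(C)=C\[C@H]2OC(=O)C(COC(C)=O)=C2CC1 | intermediate
18 | (1R,3S,6R)-3,13-diacetoxy-1-hydroperoxygermacra-4Z,7(11),10(14)-trien-12,6-olide | C=C1CCC2=C(COC(C)=O)C(=O)O[C@@H]2/C=C(/C)[C@@H](OC(C)=O)C[C@H]1OO | target

**Step count and risks**
Total steps: 9. Longest linear sequence: 9 (all from 1).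

The three steps most likely to fail:

Step 7 (the proposed new method). The ion 14 may be captured at C13 by acetate or triflate instead of losing H7, one C7/C11 epimer series has H7 syn to the leaving oxygen, and acetyl triflate could attack the C1=C10 alkene or the allylic silyl ether. The fallback uses known chemistry only, sets out from 13 and comes back at 15: acetate opens the oxirane at its CH2 carbon (CsOAc, AcOH, DMF, 50 °C) to give the tertiary alcohol (3S,6R)-13-acetoxy-11-hydroxy-3-[(tert-butyldimethylsilyl)oxy]germacra-1(10)E,4Z-dien-12,6-olide F6, and Burgess reagent (toluene, 50 °C) dehydrates F6 to 15.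

Step 5. The naked potassium enolate may deprotonate 7 or alkylate at its CH2Br carbon, and 11 is a β,γ-epoxy ketone that can suffer E1cB opening if base remains. The fallback sets out from 6 and comes back at 11: after the same oxy-Cope rearrangement the enolate is quenched with Me3SiCl to give the isolated trimethylsilyl enol ether F1. A TiCl4-promoted Mukaiyama aldol addition of F1 to 7 (CH2Cl2, −78 °C) gives the bromohydrin F2, and K2CO3 (MeCN, 0 °C) closes F2 to the oxirane 11.

Step 6. The large/small differentiation of the two ketone flanks by the CBS catalyst is not certain, so the 6S alcohol could also form in quantity. The fallback sets C6 by C–O bond formation with inversion; it sets out from 11 and comes back at 13: the 6S hydroxy ester F3 lactonises to the 6S epoxy lactone F4, LiOH (THF/H2O, 0 °C) opens F4 to the 6S hydroxy acid F5, and Mitsunobu lactonisation of F5 (PPh3, DIAD, THF, 0 °C) recloses the ring with inversion at C6 to give 13.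

Further compounds
F1 | step 5 | trimethylsilyl enol ether of (2Z,4S,6E)-4-[(tert-butyldimethylsilyl)oxy]-3,7-dimethylcyclodeca-2,6-dien-1-one | C[Si](C)(C)OC1=CCC/C(C)=C/C[C@H](O[Si](C)(C)C(C)(C)C)/C(C)=C\1
F2 | step 5 | ethyl 3-bromo-2-hydroxy-2-[(3Z,5S,7E)-5-[(tert-butyldimethylsilyl)oxy]-4,8-dimethyl-2-oxocyclodeca-3,7-dien-1-yl]propanoate | CCOC(=O)C(O)(CBr)C1CC/C(C)=C/C[C@H](O[Si](C)(C)C(C)(C)C)/C(C)=C\C1=O
F3 | step 6 | ethyl 2-[(2S,3Z,5S,7E)-5-[(tert-butyldimethylsilyl)oxy]-2-hydroxy-4,8-dimethylcyclodeca-3,7-dien-1-yl]oxirane-2-carboxylate | CCOC(=O)C1(CO1)C2CC/C(C)=C/C[C@H](O[Si](C)(C)C(C)(C)C)/C(C)=C\[C@@H]2O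
F4 | step 6 | (3S,6S)-3-[(tert-butyldimethylsilyl)oxy]-11,13-epoxygermacra-1(10)E,4Z-dien-12,6-olide | C/C1=C\C[C@H](O[Si](C)(C)C(C)(C)C)/C(C)=C\[C@@H]2OC(=O)C3(CO3)C2CC1
F5 | step 6 | 2-[(2S,3Z,5S,7E)-5-[(tert-butyldimethylsilyl)oxy]-2-hydroxy-4,8-dimethylcyclodeca-3,7-dien-1-yl]oxirane-2-carboxylic acid | OC(=O)C1(CO1)C2CC/C(C)=C/C[C@H](O[Si](C)(C)C(C)(C)C)/C(C)=C\[C@@H]2O
F6 | step 7 | (3S,6R)-13-acetoxy-11-hydroxy-3-[(tert-butyldimethylsilyl)oxy]germacra-1(10)E,4Z-dien-12,6-olide | C/C1=C\C[C@H](O[Si](C)(C)C(C)(C)C)/C(C)=C\[C@H]2OC(=O)C(O)(COC(C)=O)C2CC1
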